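## Retrosynthetic overview

1. The target is reached by acylations only: the angelate goes on the C10 hydroxyl and the p-hydroxybenzoate (phenol masked as TBS ether) on the C6 hydroxyl of a trans-fused hydroazulene whose C4 tertiary carbinol comes from isopropyl addition to a C4 ketone.
2. The seven-membered ring is formed second, by ring-closing metathesis at C8=C9 between a methallyl arm on C5 and a propenyl carbinol ether on C1.
3. The key fragment union is an intermolecular boron aldol (C5–C6 bond) between a 4,4-disubstituted cyclopentenone and 3-methylbut-3-enal, which sets C5 and C6.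
4. The cyclopentenone ring is formed first, by Wacker oxidation and intramolecular aldol condensation of an α-quaternary pent-4-enal.
5. The C1/C10 stereodiad comes from an Evans syn-aldol with crotonaldehyde followed by Fráter–Seebach methylation.

Convention (one line): C-labels in the text are daucane numbering (C1 = quaternary C–Me, C4 = C(OH)(i-Pr), C5 = ring-fusion CH, C6 = CH–O-aroyl, C8=C9 = ring alkene, C10 = CH–O-angeloyl); names use cyclopentane or azulene numbering; PMB = 4-methoxybenzyl, TES = triethylsilyl, TBS = tert-butyldimethylsilyl; standard aqueous work-up is implied.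

## Route

Step 1
Reactants: 1 (4S)-4-benzyl-1,3-oxazolidin-2-one; 2 pent-4-enoyl chloride
Product: 3 (4S)-4-benzyl-3-(pent-4-enoyl)-1,3-oxazolidin-2-one
Conditions: Et3N, DMAP (cat.), CH2Cl2, 0 °C to rt
Reagents that add atoms: none
Why: DMAP-catalysed N-acylation of the oxazolidinone gives the Evans imide, and no stereocentre is formed.

Step 2
Reactants: 3 (4S)-4-benzyl-3-(pent-4-enoyl)-1,3-oxazolidin-2-one; 4 (2E)-but-2-enal
Product: 6 (4S)-4-benzyl-3-[(2S,3R,4E)-3-hydroxy-2-(prop-2-en-1-yl)hex-4-enoyl]-1,3-oxazolidin-2-one, via dibutylboron Z-enolate of the imide 5 (not isolated)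
Conditions: n-Bu2BOTf, i-Pr2NEt, CH2Cl2, 0 °C; 4, −78 to 0 °C; then pH 7 buffer (NaH2PO4/Na2HPO4), MeOH, 30% H2O2, 0 °C
Reagents that add atoms: dibutylboron triflate CCCCB(CCCC)OS(=O)(=O)C(F)(F)F (its boron is carried only in 5 and is lost on work-up)
Why: In this Evans syn-aldol reaction the Z-boron enolate adds through a Zimmerman–Traxler chair on the face away from the benzyl group, giving the 2S,3R adduct whose carbinol carbon is the future C10 (R).

Step 3
Reactants: 6 (4S)-4-benzyl-3-[(2S,3R,4E)-3-hydroxy-2-(prop-2-en-1-yl)hex-4-enoyl]-1,3-oxazolidin-2-one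
Product: 7 methyl (2S,3R,4E)-3-hydroxy-2-(prop-2-en-1-yl)hex-4-enoate
Conditions: MeMgBr, MeOH, CH2Cl2, 0 °C (MeOMgBr formed in the flask)
Reagents that add atoms: methanol CO (delivered as bromomagnesium methoxide)
Why: Transesterification at the exocyclic imide carbonyl by the weakly basic magnesium methoxide releases the auxiliary without retro-aldol cleavage and leaves the carbinol centre untouched.

Step 4
Reactants: 7 methyl (2S,3R,4E)-3-hydroxy-2-(prop-2-en-1-yl)hex-4-enoate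
Product: 9 methyl (2S,3R,4E)-3-hydroxy-2-methyl-2-(prop-2-en-1-yl)hex-4-enoate, via dilithium alkoxide enolate 8 (not isolated)
Conditions: LiN(i-Pr)2 (2.3 equiv), THF, −78 to −20 °C; MeI, DMPU, −78 to −10 °C
Reagents that add atoms: iodomethane CI; lithium diisopropylamide [Li+].CC(C)[N-]C(C)C (its lithium is carried only in 8)
Why: In this Fráter–Seebach alkylation the chelated dianion is methylated on the face anti to the substituent of the alkoxide carbon, so the quaternary carbon (future C1) gets methyl anti and the allyl arm syn to the C10 oxygen whatever the former α-configuration was.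

Step 5
Reactants: 9 methyl (2S,3R,4E)-3-hydroxy-2-methyl-2-(prop-2-en-1-yl)hex-4-enoate
Product: 10 (2R,3R,4E)-2-methyl-2-(prop-2-en-1-yl)hex-4-ene-1,3-diol
Conditions: LiAlH4, THF, 0 °C
Reagents that add atoms: none
Why: Hydride reduction of the ester gives the 1,3-diol with both stereocentres unchanged (the C2 descriptor changes only through CIP priorities).

Step 6
Reactants: 10 (2R,3R,4E)-2-methyl-2-(prop-2-en-1-yl)hex-4-ene-1,3-diol
Product: 11 (2S,4R,5R)-2-(4-methoxyphenyl)-5-methyl-5-(prop-2-en-1-yl)-4-[(1E)-prop-1-en-1-yl]-1,3-dioxane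
Conditions: 4-MeOC6H4CH(OMe)2, PPTS (cat.), CH2Cl2, rt
Reagents that add atoms: 4-methoxybenzaldehyde dimethyl acetal COC(OC)c1ccc(OC)cc1
Why: Acid-catalysed transacetalisation closes the six-membered p-methoxybenzylidene acetal under thermodynamic control, with aryl and propenyl both equatorial (2,4-cis).

Step 7
Reactants: 11 (2S,4R,5R)-2-(4-methoxyphenyl)-5-methyl-5-(prop-2-en-1-yl)-4-[(1E)-prop-1-en-1-yl]-1,3-dioxane
Product: 12 (2R,3R,4E)-3-[(4-methoxybenzyl)oxy]-2-methyl-2-(prop-2-en-1-yl)hex-4-en-1-ol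
Conditions: i-Bu2AlH, CH2Cl2, −78 to 0 °C
Reagents that add atoms: none
Why: In this regioselective reductive acetal opening the aluminium hydride binds the less hindered primary oxygen and cleaves that C–O bond, leaving the PMB ether on the hindered secondary allylic oxygen.

Step 8
Reactants: 12 (2R,3R,4E)-3-[(4-methoxybenzyl)oxy]-2-methyl-2-(prop-2-en-1-yl)hex-4-en-1-ol
Product: 13 (2S,3R,4E)-3-[(4-methoxybenzyl)oxy]-2-methyl-2-(prop-2-en-1-yl)hex-4-enal
Conditions: Dess–Martin periodinane, CH2Cl2, rt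
Reagents that add atoms: none
Why: Dess–Martin oxidation of the neopentyl primary alcohol gives an aldehyde with no α-hydrogen, so it can neither epimerise nor enolise.

Step 9
Reactants: 13 (2S,3R,4E)-3-[(4-methoxybenzyl)oxy]-2-methyl-2-(prop-2-en-1-yl)hex-4-enal
Product: 14 (2S,3R,4E)-3-[(4-methoxybenzyl)oxy]-2-methyl-2-(2-oxopropyl)hex-4-enal
Conditions: PdCl2 (10 mol %), CuCl, O2 (1 atm), DMF/H2O 7:1, rt
Reagents that add atoms: water O (source of the ketone oxygen; O2 is the terminal oxidant)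
Why: The Tsuji–Wacker oxidation converts only the terminal alkene into the methyl ketone (Markovnikov), the internal E-propenyl ether alkene being far less reactive.

Step 10
Reactants: 14 (2S,3R,4E)-3-[(4-methoxybenzyl)oxy]-2-methyl-2-(2-oxopropyl)hex-4-enal
Product: 16 (4R)-4-[(1R,2E)-1-[(4-methoxybenzyl)oxy]but-2-en-1-yl]-4-methylcyclopent-2-en-1-one, via 3-hydroxycyclopentanone aldol 15 (not isolated)
Conditions: KOH, MeOH, rt
Reagents that add atoms: none
Why: In this intramolecular aldol condensation the methyl ketone enolate attacks the non-enolisable aldehyde and the aldol dehydrates, closing the five-membered ring as a 4,4-disubstituted cyclopentenone without touching the quaternary centre.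

Step 11
Reactants: 17 3-methylbut-3-en-1-ol
Product: 18 3-methylbut-3-enal
Conditions: Dess–Martin periodinane, NaHCO3, CH2Cl2, 0 °C; cold filtered solution used at once
Reagents that add atoms: none
Why: Buffered Dess–Martin oxidation gives the β,γ-unsaturated aldehyde without acid- or base-induced migration of the double bond into conjugation.

Step 12
Reactants: 16 (4R)-4-[(1R,2E)-1-[(4-methoxybenzyl)oxy]but-2-en-1-yl]-4-methylcyclopent-2-en-1-one; 18 3-methylbut-3-enal
Product: 20 (4S,5S)-5-[(1S)-1-hydroxy-3-methylbut-3-en-1-yl]-4-[(1R,2E)-1-[(4-methoxybenzyl)oxy]but-2-en-1-yl]-4-methylcyclopent-2-en-1-one, via dicyclohexylboron dienolate 19 (not isolated)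
Conditions: (c-C6H11)2BCl, Et3N, Et2O, 0 °C; 18 (fresh CH2Cl2 solution), −78 to −20 °C; then pH 7 buffer (NaH2PO4/Na2HPO4), MeOH, 30% H2O2, 0 °C
Reagents that add atoms: chlorodicyclohexylborane ClB(C1CCCCC1)C1CCCCC1 (its boron is carried only in 19 and is lost on work-up)
Why: In this intermolecular boron aldol, which joins the two fragments at C5–C6, the only enolisable position gives a ring-locked E-enolate that reacts through a Zimmerman–Traxler chair to the anti aldol (C6) on the enolate face carrying the small methyl group, anti to the branched CH(OPMB)propenyl arm of the neighbouring quaternary carbon (C5).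

Step 13
Reactants: 20 (4S,5S)-5-[(1S)-1-hydroxy-3-methylbut-3-en-1-yl]-4-[(1R,2E)-1-[(4-methoxybenzyl)oxy]but-2-en-1-yl]-4-methylcyclopent-2-en-1-one
Product: 21 (4S,5S)-4-[(1R,2E)-1-[(4-methoxybenzyl)oxy]but-2-en-1-yl]-4-methyl-5-[(1S)-3-methyl-1-[(triethylsilyl)oxy]but-3-en-1-yl]cyclopent-2-en-1-one
Conditions: Et3SiCl, imidazole, DMF, 0 °C to rt
Reagents that add atoms: chlorotriethylsilane CC[Si](Cl)(CC)CC
Why: Silylation of the aldol hydroxyl blocks retro-aldol and elimination pathways in the following basic steps.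

Step 14
Reactants: 21 (4S,5S)-4-[(1R,2E)-1-[(4-methoxybenzyl)oxy]but-2-en-1-yl]-4-methyl-5-[(1S)-3-methyl-1-[(triethylsilyl)oxy]but-3-en-1-yl]cyclopent-2-en-1-one
Product: 22 (2S,3S)-3-[(1R,2E)-1-[(4-methoxybenzyl)oxy]but-2-en-1-yl]-3-methyl-2-[(1S)-3-methyl-1-[(triethylsilyl)oxy]but-3-en-1-yl]cyclopentan-1-one
Conditions: [(Ph3P)CuH]6 (0.4 equiv), toluene, H2O (trace), rt
Reagents that add atoms: none
Why: Stryker conjugate reduction delivers hydride only to the enone β-carbon, leaving both isolated alkenes untouched, and the copper enolate forms on the side away from C5 so that centre is not epimerised.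

Step 15
Reactants: 22 (2S,3S)-3-[(1R,2E)-1-[(4-methoxybenzyl)oxy]but-2-en-1-yl]-3-methyl-2-[(1S)-3-methyl-1-[(triethylsilyl)oxy]but-3-en-1-yl]cyclopentan-1-one
Product: 23 (3aS,4S,8R,8aS)-8-[(4-methoxybenzyl)oxy]-6,8a-dimethyl-4-[(triethylsilyl)oxy]-1,2,3a,4,5,8-hexahydroazulen-3(8aH)-one
Conditions: second-generation Grubbs catalyst (H2IMes)(PCy3)Cl2Ru=CHPh (10 mol %), CH2Cl2 (2 mM), reflux
Reagents that add atoms: none
Why: Ring-closing metathesis between the propenyl and methallyl groups on the trans-disposed arms closes the seven-membered ring at C8=C9 with loss of propene, giving the trans-fused hydroazulenone without creating a stereocentre.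

Step 16
Reactants: 23 (3aS,4S,8R,8aS)-8-[(4-methoxybenzyl)oxy]-6,8a-dimethyl-4-[(triethylsilyl)oxy]-1,2,3a,4,5,8-hexahydroazulen-3(8aH)-one
Product: 24 (3R,3aS,4S,8R,8aS)-8-[(4-methoxybenzyl)oxy]-6,8a-dimethyl-3-(propan-2-yl)-4-[(triethylsilyl)oxy]-1,2,3,3a,4,5,8,8a-octahydroazulen-3-ol
Conditions: i-PrMgCl, CeCl3 (anhydrous), THF, −78 to −40 °C
Reagents that add atoms: isopropylmagnesium chloride CC(C)[Mg]Cl
Why: In this organocerium 1,2-addition the weakly basic isopropylcerium reagent attacks the enolisable ketone from the α-face, opposite the axial angular methyl group, so the C4 hydroxyl ends up β (cis to the methyl) and isopropyl α.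

Step 17
Reactants: 24 (3R,3aS,4S,8R,8aS)-8-[(4-methoxybenzyl)oxy]-6,8a-dimethyl-3-(propan-2-yl)-4-[(triethylsilyl)oxy]-1,2,3,3a,4,5,8,8a-octahydroazulen-3-ol
Product: 25 (3R,3aS,4S,8R,8aS)-8-[(4-methoxybenzyl)oxy]-6,8a-dimethyl-3-(propan-2-yl)-1,2,3,3a,4,5,8,8a-octahydroazulene-3,4-diol
Conditions: PPTS (cat.), MeOH, 0 °C to rt
Reagents that add atoms: none
Why: Mild acid-catalysed methanolysis removes the labile TES ether selectively, leaving the PMB ether and the tertiary alcohol intact.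

Step 18
Reactants: 26 4-hydroxybenzoic acid
Product: 28 4-[(tert-butyldimethylsilyl)oxy]benzoic acid, via bis-silylated silyl ester 27 (not isolated)
Conditions: t-BuMe2SiCl (2.2 equiv), imidazole, DMF, rt; then AcOH, THF, H2O, rt
Reagents that add atoms: tert-butyldimethylsilyl chloride CC(C)(C)[Si](C)(C)Cl
Why: Exhaustive silylation followed by selective hydrolysis of the labile silyl ester leaves the phenol protected and the acid free.

Step 19
Reactants: 25 (3R,3aS,4S,8R,8aS)-8-[(4-methoxybenzyl)oxy]-6,8a-dimethyl-3-(propan-2-yl)-1,2,3,3a,4,5,8,8a-octahydroazulene-3,4-diol; 28 4-[(tert-butyldimethylsilyl)oxy]benzoic acid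
Product: 29 (3R,3aS,4S,8R,8aS)-3-hydroxy-8-[(4-methoxybenzyl)oxy]-6,8a-dimethyl-3-(propan-2-yl)-1,2,3,3a,4,5,8,8a-octahydroazulen-4-yl 4-[(tert-butyldimethylsilyl)oxy]benzoate
Conditions: DCC, DMAP, CH2Cl2, rt
Reagents that add atoms: none
Why: Steglich esterification acylates the secondary C6 hydroxyl with retention, while the tertiary C4 hydroxyl is too hindered to react.

Step 20
Reactants: 29 (3R,3aS,4S,8R,8aS)-3-hydroxy-8-[(4-methoxybenzyl)oxy]-6,8a-dimethyl-3-(propan-2-yl)-1,2,3,3a,4,5,8,8a-octahydroazulen-4-yl 4-[(tert-butyldimethylsilyl)oxy]benzoate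
Product: 30 (3R,3aS,4S,8R,8aS)-3,8-dihydroxy-6,8a-dimethyl-3-(propan-2-yl)-1,2,3,3a,4,5,8,8a-octahydroazulen-4-yl 4-[(tert-butyldimethylsilyl)oxy]benzoate
Conditions: DDQ, CH2Cl2/pH 7 buffer (NaH2PO4/Na2HPO4), 0 °C
Reagents that add atoms: none
Why: Oxidative PMB cleavage by DDQ frees the C10 hydroxyl without affecting the esters, the aryl silyl ether or the C10 configuration.

Step 21
Reactants: 30 (3R,3aS,4S,8R,8aS)-3,8-dihydroxy-6,8a-dimethyl-3-(propan-2-yl)-1,2,3,3a,4,5,8,8a-octahydroazulen-4-yl 4-[(tert-butyldimethylsilyl)oxy]benzoate; 31 (2Z)-2-methylbut-2-enoic acid (angelic acid)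
Product: 33 (3R,3aS,4S,8R,8aS)-3-hydroxy-6,8a-dimethyl-8-{[(2Z)-2-methylbut-2-enoyl]oxy}-3-(propan-2-yl)-1,2,3,3a,4,5,8,8a-octahydroazulen-4-yl 4-[(tert-butyldimethylsilyl)oxy]benzoate, via angelic 2,4,6-trichlorobenzoic mixed anhydride 32 (not isolated)
Conditions: 2,4,6-Cl3C6H2COCl, Et3N, toluene, rt; then 30, 80 °C (no DMAP)
Reagents that add atoms: 2,4,6-trichlorobenzoyl chloride O=C(Cl)c1c(Cl)cc(Cl)cc1Cl (carried only in 32)
Why: Yamaguchi esterification without a nucleophilic catalyst acylates the secondary allylic C10 hydroxyl with retention and keeps the Z geometry of the angelate, the tertiary hydroxyl staying free.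

Step 22
Reactants: 33 (3R,3aS,4S,8R,8aS)-3-hydroxy-6,8a-dimethyl-8-{[(2Z)-2-methylbut-2-enoyl]oxy}-3-(propan-2-yl)-1,2,3,3a,4,5,8,8a-octahydroazulen-4-yl 4-[(tert-butyldimethylsilyl)oxy]benzoate
Product: 34 (3R,3aS,4S,8R,8aS)-3-hydroxy-6,8a-dimethyl-8-{[(2Z)-2-methylbut-2-enoyl]oxy}-3-(propan-2-yl)-1,2,3,3a,4,5,8,8a-octahydroazulen-4-yl 4-hydroxybenzoate (CNP0273650.2)
Conditions: HF·pyridine, pyridine, THF, 0 °C
Reagents that add atoms: none
Why: Fluoride-mediated desilylation removes the very labile aryl silyl ether under buffered conditions that leave both esters, the allylic system and the tertiary alcohol untouched.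

## Compound list

1 | (4S)-4-benzyl-1,3-oxazolidin-2-one | O=C1OC[C@H](Cc2ccccc2)N1 | starting material
2 | pent-4-enoyl chloride | C=CCCC(Cl)=O | starting material
3 | (4S)-4-benzyl-3-(pent-4-enoyl)-1,3-oxazolidin-2-one | C=CCCC(=O)N1[C@@H](Cc2ccccc2)COC1=O | intermediate
4 | (2E)-but-2-enal (crotonaldehyde) | C/C=C/C=O | starting material
5 | dibutylboron Z-enolate of 3 (not isolated) | C=CC/C=C(\OB(CCCC)CCCC)N1[C@@H](Cc2ccccc2)COC1=O | intermediate
6 | (4S)-4-benzyl-3-[(2S,3R,4E)-3-hydroxy-2-(prop-2-en-1-yl)hex-4-enoyl]-1,3-oxazolidin-2-one | C/C=C/[C@@H](O)[C@H](CC=C)C(=O)N1[C@@H](Cc2ccccc2)COC1=O | intermediate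
7 | methyl (2S,3R,4E)-3-hydroxy-2-(prop-2-en-1-yl)hex-4-enoate | C/C=C/[C@@H](O)[C@H](CC=C)C(=O)OC | intermediate
8 | dilithium alkoxide enolate of 7 (not isolated) | C/C=C/[C@@H](O[Li])C(CC=C)=C(OC)O[Li] | intermediate
9 | methyl (2S,3R,4E)-3-hydroxy-2-methyl-2-(prop-2-en-1-yl)hex-4-enoate | C/C=C/[C@@H](O)[C@](C)(CC=C)C(=O)OC | intermediate
10 | (2R,3R,4E)-2-methyl-2-(prop-2-en-1-yl)hex-4-ene-1,3-diol | C/C=C/[C@@H](O)[C@](C)(CC=C)CO | intermediate
11 | (2S,4R,5R)-2-(4-methoxyphenyl)-5-methyl-5-(prop-2-en-1-yl)-4-[(1E)-prop-1-en-1-yl]-1,3-dioxane | C/C=C/[C@H]1O[C@@H](c2ccc(OC)cc2)OC[C@@]1(C)CC=C | intermediate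
12 | (2R,3R,4E)-3-[(4-methoxybenzyl)oxy]-2-methyl-2-(prop-2-en-1-yl)hex-4-en-1-ol | C/C=C/[C@@H](OCc1ccc(OC)cc1)[C@](C)(CC=C)CO | intermediate
13 | (2S,3R,4E)-3-[(4-methoxybenzyl)oxy]-2-methyl-2-(prop-2-en-1-yl)hex-4-enal | C/C=C/[C@@H](OCc1ccc(OC)cc1)[C@](C)(CC=C)C=O | intermediate
14 | (2S,3R,4E)-3-[(4-methoxybenzyl)oxy]-2-methyl-2-(2-oxopropyl)hex-4-enal | C/C=C/[C@@H](OCc1ccc(OC)cc1)[C@](C)(CC(C)=O)C=O | intermediate
15 | (4R)-3-hydroxy-4-[(1R,2E)-1-[(4-methoxybenzyl)oxy]but-2-en-1-yl]-4-methylcyclopentan-1-one, both C3 epimers (not isolated) | C/C=C/[C@@H](OCc1ccc(OC)cc1)[C@]1(C)CC(=O)CC1O | intermediate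
16 | (4R)-4-[(1R,2E)-1-[(4-methoxybenzyl)oxy]but-2-en-1-yl]-4-methylcyclopent-2-en-1-one | C/C=C/[C@@H](OCc1ccc(OC)cc1)[C@]1(C)CC(=O)C=C1 | intermediate
17 | 3-methylbut-3-en-1-ol | C=C(C)CCO | starting material
18 | 3-methylbut-3-enal | C=C(C)CC=O | intermediate
19 | dicyclohexylboron dienolate of 16 (not isolated) | C/C=C/[C@@H](OCc1ccc(OC)cc1)[C@]1(C)C=C(OB(C2CCCCC2)C2CCCCC2)C=C1 | intermediate
20 | (4S,5S)-5-[(1S)-1-hydroxy-3-methylbut-3-en-1-yl]-4-[(1R,2E)-1-[(4-methoxybenzyl)oxy]but-2-en-1-yl]-4-methylcyclopent-2-en-1-one (ring descriptor differs from 16 by CIP priority only) | C/C=C/[C@@H](OCc1ccc(OC)cc1)[C@@]1(C)C=CC(=O)[C@@H]1[C@@H](O)CC(C)=C | intermediate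
21 | (4S,5S)-4-[(1R,2E)-1-[(4-methoxybenzyl)oxy]but-2-en-1-yl]-4-methyl-5-[(1S)-3-methyl-1-[(triethylsilyl)oxy]but-3-en-1-yl]cyclopent-2-en-1-one | C/C=C/[C@@H](OCc1ccc(OC)cc1)[C@@]1(C)C=CC(=O)[C@@H]1[C@@H](O[Si](CC)(CC)CC)CC(C)=C | intermediate
22 | (2S,3S)-3-[(1R,2E)-1-[(4-methoxybenzyl)oxy]but-2-en-1-yl]-3-methyl-2-[(1S)-3-methyl-1-[(triethylsilyl)oxy]but-3-en-1-yl]cyclopentan-1-one | C/C=C/[C@@H](OCc1ccc(OC)cc1)[C@@]1(C)CCC(=O)[C@@H]1[C@@H](O[Si](CC)(CC)CC)CC(C)=C | intermediate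
23 | (3aS,4S,8R,8aS)-8-[(4-methoxybenzyl)oxy]-6,8a-dimethyl-4-[(triethylsilyl)oxy]-1,2,3a,4,5,8-hexahydroazulen-3(8aH)-one | COc1ccc(cc1)CO[C@@H]1C=C(C)C[C@H](O[Si](CC)(CC)CC)[C@@H]2[C@]1(C)CCC2=O | intermediate
24 | (3R,3aS,4S,8R,8aS)-8-[(4-methoxybenzyl)oxy]-6,8a-dimethyl-3-(propan-2-yl)-4-[(triethylsilyl)oxy]-1,2,3,3a,4,5,8,8a-octahydroazulen-3-ol | COc1ccc(cc1)CO[C@@H]1C=C(C)C[C@H](O[Si](CC)(CC)CC)[C@@H]2[C@]1(C)CC[C@@]2(O)C(C)C | intermediate
25 | (3R,3aS,4S,8R,8aS)-8-[(4-methoxybenzyl)oxy]-6,8a-dimethyl-3-(propan-2-yl)-1,2,3,3a,4,5,8,8a-octahydroazulene-3,4-diol | COc1ccc(cc1)CO[C@@H]1C=C(C)C[C@H](O)[C@@H]2[C@]1(C)CC[C@@]2(O)C(C)C | intermediate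
26 | 4-hydroxybenzoic acid | OC(=O)c1ccc(O)cc1 | starting material
27 | tert-butyldimethylsilyl 4-[(tert-butyldimethylsilyl)oxy]benzoate (not isolated) | CC(C)(C)[Si](C)(C)Oc1ccc(cc1)C(=O)O[Si](C)(C)C(C)(C)C | intermediate
28 | 4-[(tert-butyldimethylsilyl)oxy]benzoic acid | CC(C)(C)[Si](C)(C)Oc1ccc(cc1)C(=O)O | intermediate
29 | (3R,3aS,4S,8R,8aS)-3-hydroxy-8-[(4-methoxybenzyl)oxy]-6,8a-dimethyl-3-(propan-2-yl)-1,2,3,3a,4,5,8,8a-octahydroazulen-4-yl 4-[(tert-butyldimethylsilyl)oxy]benzoate | COc1ccc(cc1)CO[C@@H]1C=C(C)C[C@H](OC(=O)c2ccc(O[Si](C)(C)C(C)(C)C)cc2)[C@@H]2[C@]1(C)CC[C@@]2(O)C(C)C | intermediate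
30 | (3R,3aS,4S,8R,8aS)-3,8-dihydroxy-6,8a-dimethyl-3-(propan-2-yl)-1,2,3,3a,4,5,8,8a-octahydroazulen-4-yl 4-[(tert-butyldimethylsilyl)oxy]benzoate | O[C@@H]1C=C(C)C[C@H](OC(=O)c2ccc(O[Si](C)(C)C(C)(C)C)cc2)[C@@H]2[C@]1(C)CC[C@@]2(O)C(C)C | intermediate
31 | (2Z)-2-methylbut-2-enoic acid (angelic acid) | C/C=C(/C)C(=O)O | starting material
32 | (2Z)-2-methylbut-2-enoic 2,4,6-trichlorobenzoic anhydride (not isolated) | C/C=C(/C)C(=O)OC(=O)c1c(Cl)cc(Cl)cc1Cl | intermediate
33 | (3R,3aS,4S,8R,8aS)-3-hydroxy-6,8a-dimethyl-8-{[(2Z)-2-methylbut-2-enoyl]oxy}-3-(propan-2-yl)-1,2,3,3a,4,5,8,8a-octahydroazulen-4-yl 4-[(tert-butyldimethylsilyl)oxy]benzoate | C/C=C(/C)C(=O)O[C@@H]1C=C(C)C[C@H](OC(=O)c2ccc(O[Si](C)(C)C(C)(C)C)cc2)[C@@H]2[C@]1(C)CC[C@@]2(O)C(C)C | intermediate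
34 | (3R,3aS,4S,8R,8aS)-3-hydroxy-6,8a-dimethyl-8-{[(2Z)-2-methylbut-2-enoyl]oxy}-3-(propan-2-yl)-1,2,3,3a,4,5,8,8a-octahydroazulen-4-yl 4-hydroxybenzoate | C/C=C(/C)C(=O)O[C@@H]1C=C(C)C[C@H](OC(=O)c2ccc(O)cc2)[C@@H]2[C@]1(C)CC[C@@]2(O)C(C)C | target

## Step count and risks

Total step count: 22.
Longest linear sequence: 20 steps (steps 1–10, 12–17 and 19–22, from 1 and 2 to 34); steps 11 and 18 are side branches.

Three steps most likely to fail:

Step 12 (key aldol). The aldehyde is prone to double-bond migration, and the anti:syn ratio at the new carbinol may be modest. If so, the carbinol stereocentre is set later by a hydroxyl-directed reduction instead of by the aldol. The epimer mixture is carried unchanged through steps 13–17. The fallback then sets out from 25 (as a mixture of epimers at the secondary carbinol). Dess–Martin periodinane oxidises only the secondary alcohol and gives (3R,3aR,8R,8aS)-3-hydroxy-8-[(4-methoxybenzyl)oxy]-6,8a-dimethyl-3-(propan-2-yl)-1,2,3,3a,5,8-hexahydroazulen-4(8aH)-one F1. Reduction of this β-hydroxy ketone with Me4NBH(OAc)3 in MeCN/AcOH at −20 °C follows (Evans–Saksena reduction). The boron bound to the β-oriented tertiary hydroxyl delivers hydride to the β-face of the ketone, so only the 1,3-anti (α) alcohol forms. The fallback comes back to the route at 25 as a single epimer.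

Step 15 (ring-closing metathesis). A trisubstituted cycloheptene has to form from a 1,1-disubstituted alkene and a propenyl group next to a quaternary carbon and a bulky PMB ether, so carbene loading may be too slow. The fallback sets out from 22 and changes the substrate to a hydroxyl-assisted ring closure. DDQ (CH2Cl2/pH 7 buffer) first removes the PMB group to give (2S,3S)-3-[(1R,2E)-1-hydroxybut-2-en-1-yl]-3-methyl-2-[(1S)-3-methyl-1-[(triethylsilyl)oxy]but-3-en-1-yl]cyclopentan-1-one F2. Its free, less hindered allylic alcohol accelerates ruthenium loading at the propenyl group. Metathesis with the same ruthenium catalyst then gives (3aS,4S,8R,8aS)-8-hydroxy-6,8a-dimethyl-4-[(triethylsilyl)oxy]-1,2,3a,4,5,8-hexahydroazulen-3(8aH)-one F3. The hydroxyl is re-protected under neutral conditions that spare the TES ether (2-(4-methoxybenzyloxy)-4-methylquinoline, MeOTf, MgO, PhCF3, rt). The fallback comes back to the route at 23.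

Step 21 (angeloylation). The C10 hydroxyl is secondary, allylic and next to a quaternary carbon, and forcing conditions can isomerise the angelate to the tiglate. The fallback sets out from 30 and builds the Z-alkene on the ester instead of transferring it. Steglich esterification (DCC, DMAP) with 2-[bis(2-methylphenoxy)phosphoryl]propanoic acid, a small unhindered acyl donor, gives (3R,3aS,4S,8R,8aS)-8-({2-[bis(2-methylphenoxy)phosphoryl]propanoyl}oxy)-3-hydroxy-6,8a-dimethyl-3-(propan-2-yl)-1,2,3,3a,4,5,8,8a-octahydroazulen-4-yl 4-[(tert-butyldimethylsilyl)oxy]benzoate F4. An Ando-type Z-selective Horner–Wadsworth–Emmons reaction with acetaldehyde (NaI, DBU, THF, 0 °C) then forms the (Z)-2-methylbut-2-enoate. The fallback comes back to the route at 33.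

## Further compounds

F1 | step 12 | (3R,3aR,8R,8aS)-3-hydroxy-8-[(4-methoxybenzyl)oxy]-6,8a-dimethyl-3-(propan-2-yl)-1,2,3,3a,5,8-hexahydroazulen-4(8aH)-one | COc1ccc(cc1)CO[C@@H]1C=C(C)CC(=O)[C@@H]2[C@]1(C)CC[C@@]2(O)C(C)C
F2 | step 15 | (2S,3S)-3-[(1R,2E)-1-hydroxybut-2-en-1-yl]-3-methyl-2-[(1S)-3-methyl-1-[(triethylsilyl)oxy]but-3-en-1-yl]cyclopentan-1-one | C/C=C/[C@@H](O)[C@@]1(C)CCC(=O)[C@@H]1[C@@H](O[Si](CC)(CC)CC)CC(C)=C
F3 | step 15 | (3aS,4S,8R,8aS)-8-hydroxy-6,8a-dimethyl-4-[(triethylsilyl)oxy]-1,2,3a,4,5,8-hexahydroazulen-3(8aH)-one | O[C@@H]1C=C(C)C[C@H](O[Si](CC)(CC)CC)[C@@H]2[C@]1(C)CCC2=O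
F4 | step 21 | (3R,3aS,4S,8R,8aS)-8-({2-[bis(2-methylphenoxy)phosphoryl]propanoyl}oxy)-3-hydroxy-6,8a-dimethyl-3-(propan-2-yl)-1,2,3,3a,4,5,8,8a-octahydroazulen-4-yl 4-[(tert-butyldimethylsilyl)oxy]benzoate (both epimers at the phosphonate carbon) | CC(C(=O)O[C@@H]1C=C(C)C[C@H](OC(=O)c2ccc(O[Si](C)(C)C(C)(C)C)cc2)[C@@H]2[C@]1(C)CC[C@@]2(O)C(C)C)P(=O)(Oc1ccccc1C)Oc1ccccc1C
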